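**Plan**
- Retrosynthesis (labdane numbering): the 19-tiglate and the C13 silyl ether are cut first. Then C7–C8 and C5–C10 are cut together, which opens rings B and A to an acyclic keto-enyne. That chain is cut at C9–C10 (conjugate addition) and C3–C4 (lactam alkylation).
- Forward: a valinol-derived bicyclic lactam (C4–C7, C19), 5-iodopent-1-yne (C1–C3, C10, C20), (R)-linalool (C9, C11–C16) and a two-carbon ylide (C8, C17) are joined to keto-enyne 19. One gold-catalysed operation then closes ring A and ring B.
- Enabling feature: C6 is the one ring-B carbon bonded to both C5 and C7, so as a ketone it makes both of them enol carbons. C10 bears a methyl (C20) and C8 a methylene (C17), so they are the substituted ends of a C10=C20 alkene and a C8≡C17 alkyne.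
- Stereochemistry: C13 from (R)-linalool; C4 from the lactam auxiliary; C9 from Rh/(R)-BINAP; C10 and C5 in the key step (chair closure of ring A).
- The helper C6=O is removed through its tosylhydrazone; the C19 ester is reduced and esterified with the tigloyl group; the silyl group is removed last.

Key step: step 12

Remark: the second alkylation of the bicyclic lactam is taken to occur anti to the angular methyl group (endo), which corresponds to S at the future C4.

**Step 1**
Reactants: 1 5-iodopent-1-yne
Product: 3 2-bromo-5-iodopent-1-ene, via alkenylborane 2 (not isolated)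
Conditions: B-bromo-9-BBN, CH2Cl2, 0 °C to rt; then AcOH, 0 °C
Reagents that add atoms: B-bromo-9-borabicyclo[3.3.1]nonane, BrB1C2CCCC1CCC2
Why: syn-bromoboration of the terminal alkyne puts Br on the internal carbon and protodeboronation gives the 2-bromo-1-alkene (haloboration–protonolysis); the primary iodide is not touched.

**Step 2**
Reactants: 4 (3S,7aR)-3-isopropyl-7a-methyltetrahydropyrrolo[2,1-b]oxazol-5(6H)-one
Product: 5 6-methyl lactam (both C6 epimers)
Conditions: LDA, THF, −78 °C; MeI
Reagents that add atoms: iodomethane, CI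
Why: lactam enolate alkylation; the configuration at C6 is irrelevant because this centre is enolised again in step 3.

**Step 3**
Reactants: 5 6-methyl lactam; 3 2-bromo-5-iodopent-1-ene
Product: 6 (3S,6S,7aR)-6-(4-bromopent-4-en-1-yl)-3-isopropyl-6,7a-dimethyl lactam
Conditions: LDA, THF/DMPU, −78 to −20 °C
Reagents that add atoms: none
Why: bicyclic-lactam enolate alkylation; the second electrophile should enter on the endo face, anti to the angular methyl, which sets the quaternary centre (future C4) as S; only the primary iodide reacts, the vinyl bromide is inert.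

**Step 4**
Reactants: 6 vinyl bromide lactam
Product: 7 (3S,6S,7aR)-alkenylboronate lactam (pinacol ester at the future C10)
Conditions: B2pin2, PdCl2(PPh3)2 (3 mol %), PPh3, KOPh, PhMe, 50 °C
Reagents that add atoms: bis(pinacolato)diboron, CC1(C)OB(OC1(C)C)B1OC(C)(C)C(C)(C)O1
Why: Miyaura borylation of a 1-alkenyl bromide; the lactam and the N,O-ketal tolerate the weak base.

**Step 5**
Reactants: 8 (R)-linalool
Product: 9 (R)-linalool tert-butyldimethylsilyl ether
Conditions: TBSOTf, 2,6-lutidine, CH2Cl2, 0 °C to rt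
Reagents that add atoms: tert-butyldimethylsilyl triflate, CC(C)(C)[Si](C)(C)OS(=O)(=O)C(F)(F)F
Why: silylation of the tertiary allylic alcohol with the reactive triflate; C13 is carried from the chiral pool.

**Step 6**
Reactants: 9 linalool TBS ether
Product: 11 (R)-4-(tert-butyldimethylsilyloxy)-4-methylhex-5-enal, via diol 10 (not isolated)
Conditions: OsO4 (2 mol %), NaIO4, 2,6-lutidine, dioxane/H2O, rt
Reagents that add atoms: sodium periodate, [Na+].[O-]I(=O)(=O)=O (its oxygen reaches the product through catalytic OsO4)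
Why: Lemieux–Johnson cleavage; the electron-rich trisubstituted alkene should be dihydroxylated well before the vinyl group on the fully substituted silyloxy carbon.

**Step 7**
Reactants: 11 aldehyde
Product: 12 (2E,6R)-6-(tert-butyldimethylsilyloxy)-6-methylocta-2,7-dienal
Conditions: Ph3P=CHCHO, PhMe, 80 °C
Reagents that add atoms: (triphenylphosphoranylidene)acetaldehyde, O=CC=P(c1ccccc1)(c1ccccc1)c1ccccc1
Why: Wittig reaction with a stabilised ylide, E-selective; it adds C8 and C17.

**Step 8**
Reactants: 7 alkenylboronate lactam; 12 enal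
Product: 13 (3S,6R)-3-alkenyl aldehyde (C9–C10 bond made, 9S)
Conditions: [Rh(OH)((R)-BINAP)]2 (3 mol % Rh), KOH (0.3 eq), dioxane/H2O 10:1, 40 °C
Reagents that add atoms: none
Why: Hayashi–Miyaura conjugate addition of an alkenylboron reagent; the (R)-BINAP–rhodium alkenyl should add to the enal face that gives 9S, following the model for (E)-β-alkyl acceptors, under catalyst control.

**Step 9**
Reactants: 13 aldehyde
Product: 15 terminal alkyne lactam (9R by rule, same geometry), via alkenyl nonaflate 14 (not isolated)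
Conditions: C4F9SO2F, phosphazene base P2-Et (2.5 eq), DMF, −20 °C to rt
Reagents that add atoms: none
Why: enol nonaflate formation and elimination convert CH2–CHO into C≡CH; only the aldehyde is enolisable because the lactam α-carbon is quaternary, and C9 is β to the carbonyl so it is not epimerised.

**Step 10**
Reactants: 15 alkyne lactam
Product: 17 (2S,7R,10R)-10-(tert-butyldimethylsilyloxy)-7-ethynyl-2,10-dimethyl-6-methylidene-2-(2-oxopropyl)dodec-11-enal, via carbinolamine 16 (not isolated)
Conditions: NaAlH2(OCH2CH2OMe)2, PhMe/THF, −20 °C to rt; then 1 M Bu4NH2PO4, EtOH/H2O, 70 °C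
Reagents that add atoms: water, O
Why: reduction of the lactam carbonyl to the carbinolamine and buffered hydrolysis release the C19 aldehyde, unmask the C6 methyl ketone and remove valinol; the quaternary C4 cannot epimerise and the tertiary silyl ether should survive the near-neutral buffer.

**Step 11**
Reactants: 17 keto aldehyde
Product: 19 methyl (2S,7R,10R)-10-(tert-butyldimethylsilyloxy)-7-ethynyl-2,10-dimethyl-6-methylidene-2-(2-oxopropyl)dodec-11-enoate, via keto acid 18 (not isolated)
Conditions: NaClO2, NaH2PO4, 2-methyl-2-butene, t-BuOH/H2O, 0 °C; then TMSCHN2, PhMe/MeOH, 0 °C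
Reagents that add atoms: sodium chlorite, [Na+].[O-]Cl=O; (trimethylsilyl)diazomethane, C[Si](C)(C)C=[N+]=[N-]
Why: Pinnick oxidation is specific for the aldehyde (ketone, alkyne and alkenes are protected by the scavenger) and diazomethane-type esterification gives the ester.

**Step 12**
Reactants: 19 keto ester enyne
Product: 21 methyl (4S,5R,9S,10R,13R)-13-(tert-butyldimethylsilyloxy)-6-oxolabda-8(17),14-dien-19-oate, via monocyclic ketone 20 (not isolated)
Conditions: [1,3-bis(2,6-diisopropylphenyl)imidazol-2-ylidene]AuCl (5 mol %), AgNTf2 (5 mol %), 4 Å MS, PhMe, 70 °C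
Reagents that add atoms: none
Why: Proposed new method: cationic monovalent gold activates the C10=C20 alkene and the C5 enol of the C6 ketone adds in Markovnikov sense anti to gold (6-exo-trig, ring A; protodeauration makes C20 the C10 methyl), after which the C7 enol of the same ketone adds to the gold-activated C8≡C17 alkyne (6-exo-dig, ring B; protodeauration leaves the 8(17)-methylene). The closest known reaction types are the gold-catalysed intramolecular hydroalkylation of unactivated alkenes with simple ketones and the gold-catalysed Conia-ene or silyl enol ether carbocyclisation onto alkynes; new is their combination through both α-carbons of one methyl ketone. The order is enforced by the chain: before ring A exists, C5 and C7 could reach the alkyne only through 8- or 10-membered rings and C7 cannot reach the alkene. C10 is set in a chair transition state for ring A with the C6 enol carbon and the branched C9 equatorial and the C19 ester (smaller A value than CH3) axial, so C20 becomes axial and syn to C19; the stored C9 centre then places C11 equatorial in ring B. C5 forms with H trans to C20 in the same chair, which is also the more stable ring fusion of the 6-oxodecalin. The step needs ring A to close before the alkyne is consumed otherwise and the β,γ-unsaturated ketone to survive; dry aprotic conditions, a non-coordinating counter-ion and immediate use in step 13 should serve this.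

**Step 13**
Reactants: 21 bicyclic ketone
Product: 22 C6 tosylhydrazone of 21
Conditions: TsNHNH2, MgSO4, THF/MeOH, 40 °C, no added acid
Reagents that add atoms: p-toluenesulfonyl hydrazide, Cc1ccc(S(=O)(=O)NN)cc1
Why: hydrazone condensation at the only ketone; acid is left out so that the 8(17) alkene is not drawn into conjugation.

**Step 14**
Reactants: 22 tosylhydrazone
Product: 24 methyl (13R)-13-(tert-butyldimethylsilyloxy)labda-8(17),14-dien-19-oate, via borylhydrazine 23 (not isolated)
Conditions: catecholborane, CHCl3, 0 °C to rt; then NaOAc·3H2O, 60 °C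
Reagents that add atoms: none
Why: mild Wolff–Kishner-type deoxygenation (hydride addition to C=N, loss of sulfinate and N2); the non-conjugated alkenes and the ester are not touched, so the helper C6 oxygen is removed.

**Step 15**
Reactants: 24 methyl ester
Product: 25 (13R)-13-(tert-butyldimethylsilyloxy)labda-8(17),14-dien-19-ol
Conditions: LiAlH4, Et2O, 0 °C to reflux
Reagents that add atoms: none
Why: hydride reduction of the hindered axial ester to the C19 primary alcohol; silyl ether and alkenes are inert.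

**Step 16**
Reactants: 25 alcohol
Product: 26 (13R)-13-(tert-butyldimethylsilyloxy)labda-8(17),14-dien-19-yl (E)-2-methylbut-2-enoate
Conditions: tigloyl chloride, pyridine, DMAP (cat.), CH2Cl2, 40 °C
Reagents that add atoms: (E)-2-methylbut-2-enoyl chloride, C/C=C(\C)C(=O)Cl
Why: DMAP-catalysed acylation of the neopentyl primary alcohol; the tertiary C13 oxygen is still protected, and the E acid chloride keeps its geometry.

**Step 17**
Reactants: 26 silyl ether
Product: 27 (4S,5R,9S,10R,13R)-13-hydroxylabda-8(17),14-dien-19-yl (E)-2-methylbut-2-enoate (target)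
Conditions: Bu4NF, AcOH (1:1), THF, 50 °C
Reagents that add atoms: none
Why: buffered fluoride desilylation frees the tertiary allylic alcohol without ionising it and without cleaving the tiglate.

**Compound list**
1 | 5-iodopent-1-yne | C#CCCCI | starting material
2 | (Z)-9-(2-bromo-5-iodopent-1-en-1-yl)-9-borabicyclo[3.3.1]nonane | Br/C(CCCI)=C\B1C2CCCC1CCC2 | intermediate (not isolated)
3 | 2-bromo-5-iodopent-1-ene | C=C(Br)CCCI | intermediate
4 | (3S,7aR)-3-isopropyl-7a-methyltetrahydropyrrolo[2,1-b]oxazol-5(6H)-one | CC(C)[C@H]1CO[C@]2(C)CCC(=O)N12 | starting material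
5 | (3S,7aR)-3-isopropyl-6,7a-dimethyltetrahydropyrrolo[2,1-b]oxazol-5(6H)-one, C6 epimers | CC(C)[C@H]1CO[C@]2(C)CC(C)C(=O)N12 | intermediate
6 | (3S,6S,7aR)-6-(4-bromopent-4-en-1-yl)-3-isopropyl-6,7a-dimethyltetrahydropyrrolo[2,1-b]oxazol-5(6H)-one | CC(C)[C@H]1CO[C@]2(C)C[C@](C)(CCCC(Br)=C)C(=O)N12 | intermediate
7 | (3S,6S,7aR)-3-isopropyl-6,7a-dimethyl-6-[4-(4,4,5,5-tetramethyl-1,3,2-dioxaborolan-2-yl)pent-4-en-1-yl]tetrahydropyrrolo[2,1-b]oxazol-5(6H)-one | CC(C)[C@H]1CO[C@]2(C)C[C@](C)(CCCC(=C)B3OC(C)(C)C(C)(C)O3)C(=O)N12 | intermediate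
8 | (R)-linalool | C=C[C@](C)(O)CCC=C(C)C | starting material
9 | (R)-linalool tert-butyldimethylsilyl ether | C=C[C@](C)(O[Si](C)(C)C(C)(C)C)CCC=C(C)C | intermediate
10 | (6R)-6-(tert-butyldimethylsilyloxy)-2,6-dimethyloct-7-ene-2,3-diol | C=C[C@](C)(O[Si](C)(C)C(C)(C)C)CCC(O)C(C)(C)O | intermediate (not isolated)
11 | (R)-4-(tert-butyldimethylsilyloxy)-4-methylhex-5-enal | C=C[C@](C)(O[Si](C)(C)C(C)(C)C)CCC=O | intermediate
12 | (2E,6R)-6-(tert-butyldimethylsilyloxy)-6-methylocta-2,7-dienal | C=C[C@](C)(O[Si](C)(C)C(C)(C)C)CC/C=C/C=O | intermediate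
13 | (3S,6R)-6-(tert-butyldimethylsilyloxy)-6-methyl-3-{5-[(3S,6S,7aR)-lactam-6-yl]pent-1-en-2-yl}oct-7-enal | C=C[C@](C)(O[Si](C)(C)C(C)(C)C)CC[C@@H](CC=O)C(=C)CCC[C@@]1(C)C[C@@]2(C)OC[C@H](C(C)C)N2C1=O | intermediate
14 | enol nonaflate of 13 | C=C[C@](C)(O[Si](C)(C)C(C)(C)C)CC[C@@H](C=COS(=O)(=O)C(F)(F)C(F)(F)C(F)(F)C(F)(F)F)C(=C)CCC[C@@]1(C)C[C@@]2(C)OC[C@H](C(C)C)N2C1=O | intermediate (not isolated)
15 | (3S,6S,7aR)-6-[(5R,8R)-8-(tert-butyldimethylsilyloxy)-5-ethynyl-8-methyl-4-methylidenedec-9-en-1-yl]-3-isopropyl-6,7a-dimethyltetrahydropyrrolo[2,1-b]oxazol-5(6H)-one | C=C[C@](C)(O[Si](C)(C)C(C)(C)C)CC[C@@H](C#C)C(=C)CCC[C@@]1(C)C[C@@]2(C)OC[C@H](C(C)C)N2C1=O | intermediate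
16 | 5-hydroxy carbinolamine from 15 | C=C[C@](C)(O[Si](C)(C)C(C)(C)C)CC[C@@H](C#C)C(=C)CCC[C@@]1(C)C[C@@]2(C)OC[C@H](C(C)C)N2C1O | intermediate (not isolated)
17 | (2S,7R,10R)-10-(tert-butyldimethylsilyloxy)-7-ethynyl-2,10-dimethyl-6-methylidene-2-(2-oxopropyl)dodec-11-enal | C=C[C@](C)(O[Si](C)(C)C(C)(C)C)CC[C@@H](C#C)C(=C)CCC[C@](C)(C=O)CC(C)=O | intermediate
18 | (2S,7R,10R)-10-(tert-butyldimethylsilyloxy)-7-ethynyl-2,10-dimethyl-6-methylidene-2-(2-oxopropyl)dodec-11-enoic acid | C=C[C@](C)(O[Si](C)(C)C(C)(C)C)CC[C@@H](C#C)C(=C)CCC[C@](C)(C(=O)O)CC(C)=O | intermediate (not isolated)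
19 | methyl (2S,7R,10R)-10-(tert-butyldimethylsilyloxy)-7-ethynyl-2,10-dimethyl-6-methylidene-2-(2-oxopropyl)dodec-11-enoate | C=C[C@](C)(O[Si](C)(C)C(C)(C)C)CC[C@@H](C#C)C(=C)CCC[C@](C)(C(=O)OC)CC(C)=O | intermediate
20 | methyl (1S,2R,3R)-2-acetyl-3-[(3S,6R)-6-(tert-butyldimethylsilyloxy)-6-methyloct-7-en-1-yn-3-yl]-1,3-dimethylcyclohexane-1-carboxylate | C=C[C@](C)(O[Si](C)(C)C(C)(C)C)CC[C@@H](C#C)[C@@]1(C)CCC[C@](C)(C(=O)OC)[C@@H]1C(C)=O | intermediate (not isolated)
21 | methyl (4S,5R,9S,10R,13R)-13-(tert-butyldimethylsilyloxy)-6-oxolabda-8(17),14-dien-19-oate | C=C[C@](C)(O[Si](C)(C)C(C)(C)C)CC[C@H]1C(=C)CC(=O)[C@H]2[C@@](C)(C(=O)OC)CCC[C@]12C | intermediate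
22 | C6 p-toluenesulfonylhydrazone of 21 | C=C[C@](C)(O[Si](C)(C)C(C)(C)C)CC[C@H]1C(=C)CC(=NNS(=O)(=O)c3ccc(C)cc3)[C@H]2[C@@](C)(C(=O)OC)CCC[C@]12C | intermediate
23 | N-(1,3,2-benzodioxaborol-2-yl)-N'-tosylhydrazine at C6 | C=C[C@](C)(O[Si](C)(C)C(C)(C)C)CC[C@H]1C(=C)CC(N(B3Oc4ccccc4O3)NS(=O)(=O)c3ccc(C)cc3)[C@H]2[C@@](C)(C(=O)OC)CCC[C@]12C | intermediate (not isolated)
24 | methyl (13R)-13-(tert-butyldimethylsilyloxy)labda-8(17),14-dien-19-oate | C=C[C@](C)(O[Si](C)(C)C(C)(C)C)CC[C@H]1C(=C)CC[C@H]2[C@@](C)(C(=O)OC)CCC[C@]12C | intermediate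
25 | (13R)-13-(tert-butyldimethylsilyloxy)labda-8(17),14-dien-19-ol | C=C[C@](C)(O[Si](C)(C)C(C)(C)C)CC[C@H]1C(=C)CC[C@H]2[C@@](C)(CO)CCC[C@]12C | intermediate
26 | (13R)-13-(tert-butyldimethylsilyloxy)labda-8(17),14-dien-19-yl (E)-2-methylbut-2-enoate | C=C[C@](C)(O[Si](C)(C)C(C)(C)C)CC[C@H]1C(=C)CC[C@H]2[C@@](C)(COC(=O)/C(C)=C/C)CCC[C@]12C | intermediate
27 | (4S,5R,9S,10R,13R)-13-hydroxylabda-8(17),14-dien-19-yl (E)-2-methylbut-2-enoate | C=C[C@](C)(O)CC[C@H]1C(=C)CC[C@H]2[C@@](C)(COC(=O)/C(C)=C/C)CCC[C@]12C | target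

**Count**
Total steps: 17. Longest linear sequence: 13 steps (steps 5–17 from (R)-linalool; equally 2–4 and 8–17 from the lactam).

**Steps most likely to fail**

Step 12 (Proposed new method). What may go wrong: the alkyne may be consumed (hydration, or attack by the C13 silyloxy oxygen) before ring A has closed; the face selectivity at C10 may be poor; and the 8(17) double bond may migrate into conjugation with C6=O under acid catalysis. The fallback makes the two bonds one after the other by known reactions. It sets out from keto ester 19. A thermal Conia-ene reaction (degassed diphenyl ether, silylated sealed tube, about 330 °C) should close ring A only: the enol hydrogen is delivered to C20 through a six-membered transition state, while the linear alkyne cannot be reached in the same way. This gives the monocyclic ketone 20, now isolated. TBSOTf/Et3N should give the less substituted silyl enol ether F1. [AuCl(PPh3)]/AgBF4 in CH2Cl2/MeOH at 20 °C (silyl enol ether carbocyclisation, 6-exo-dig) then closes ring B under near-neutral conditions, and the route is rejoined at ketone 21.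

Step 8. What may go wrong: protodeboronation of the hindered α-substituted alkenylboronate and competing 1,2-addition to the enal. The fallback replaces catalyst control by auxiliary control and sets out from aldehyde 11 and vinyl bromide 6. Wittig reaction of 11 with (R)-4-phenyl-3-[(triphenylphosphoranylidene)acetyl]oxazolidin-2-one gives the N-enoyl oxazolidinone F2. Bromide 6 is converted with t-BuLi at −78 °C and CuBr·SMe2 into the alkenylcopper reagent, which should add to F2 anti to the phenyl group to give the imide F3. LiBH4 removes the auxiliary and gives the primary alcohol F4, and Dess–Martin oxidation rejoins the route at aldehyde 13.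

Step 13 (with step 14). What may go wrong: slow hydrazone formation at the hindered C6 ketone and migration of the 8(17) alkene into conjugation before or during reduction. The fallback removes the oxygen as an alcohol by a radical route and sets out from ketone 21. Luche reduction (NaBH4, CeCl3, MeOH, −40 °C) should give the 6β-alcohol, which closes onto the axial ester to the 19,6β-lactone F5. LiAlH4 gives the 6β,19-diol F6. Tigloyl chloride in pyridine at 0 °C should acylate only the primary hydroxyl to give the hydroxy tiglate F7. PhOC(S)Cl/DMAP gives the thionocarbonate F8, and Bu3SnH/AIBN (Barton–McCombie deoxygenation) rejoins the route at tiglate 26.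

**Further compounds**
F1 | step 12 | tert-butyldimethylsilyl enol ether (C6=C7) of monocyclic ketone 20 | C=C[C@](C)(O[Si](C)(C)C(C)(C)C)CC[C@@H](C#C)[C@@]1(C)CCC[C@](C)(C(=O)OC)[C@@H]1C(=C)O[Si](C)(C)C(C)(C)C
F2 | step 8 | (R)-3-[(2E,6R)-6-(tert-butyldimethylsilyloxy)-6-methylocta-2,7-dienoyl]-4-phenyloxazolidin-2-one | C=C[C@](C)(O[Si](C)(C)C(C)(C)C)CC/C=C/C(=O)N1[C@H](c2ccccc2)COC1=O
F3 | step 8 | (3S)-conjugate adduct imide (acyl oxazolidinone analogue of 13) | C=C[C@](C)(O[Si](C)(C)C(C)(C)C)CC[C@@H](CC(=O)N3[C@H](c4ccccc4)COC3=O)C(=C)CCC[C@@]1(C)C[C@@]2(C)OC[C@H](C(C)C)N2C1=O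
F4 | step 8 | primary alcohol corresponding to aldehyde 13 | C=C[C@](C)(O[Si](C)(C)C(C)(C)C)CC[C@@H](CCO)C(=C)CCC[C@@]1(C)C[C@@]2(C)OC[C@H](C(C)C)N2C1=O
F5 | step 13 | (13R)-13-(tert-butyldimethylsilyloxy)labda-8(17),14-dien-19,6β-olide | C=C[C@](C)(O[Si](C)(C)C(C)(C)C)CC[C@H]1C(=C)C[C@H]3[C@H]2[C@@](C)(C(=O)O3)CCC[C@]12C
F6 | step 13 | (13R)-13-(tert-butyldimethylsilyloxy)labda-8(17),14-diene-6β,19-diol | C=C[C@](C)(O[Si](C)(C)C(C)(C)C)CC[C@H]1C(=C)C[C@H](O)[C@H]2[C@@](C)(CO)CCC[C@]12C
F7 | step 13 | 6β-hydroxy analogue of tiglate 26 | C=C[C@](C)(O[Si](C)(C)C(C)(C)C)CC[C@H]1C(=C)C[C@H](O)[C@H]2[C@@](C)(COC(=O)/C(C)=C/C)CCC[C@]12C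
F8 | step 13 | 6β-O-phenoxythiocarbonyl derivative of F7 | C=C[C@](C)(O[Si](C)(C)C(C)(C)C)CC[C@H]1C(=C)C[C@H](OC(=S)Oc3ccccc3)[C@H]2[C@@](C)(COC(=O)/C(C)=C/C)CCC[C@]12C
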